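Readings and results were generated by integration with constants of no real substance; scatter was added.

The target at the end is one member of a pair: it shares the converted substrate with the isomer of the product, and the ratio of these two amounts gives both answers.

- Sunday's: substrate 1 M; partner 1.8 equiv (in portions, 3); the very flask that is asked about, followed so far; portions every 15 min
- flask: substrate 1.0 M; partner 1.80 equiv (in portions, 3); time 15 h; the portions of partner follow each other after 15 min, the first at the start

Sunday's run (percent of the substrate charged)

| time / h | substrate / % | target / % | isomer of the product / % | intermediate / % |
|---|---|---|---|---|
| 0.667 | 23.7 | 59.8 | 12.9 | 4.9 |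
| 1.00 | 7.6 | 70.6 | 15.1 | 6.5 |
| 1.50 | 1.7 | 75.3 | 17.6 | 5.7 |
| 2.50 | 1.2 | 76.7 | 15.9 | 6.3 |
| 5.00 | 0 | 78.0 | 15.6 | 5.3 |
| 8.00 | 0 | 76.6 | 18.1 | 6.2 |

(scatter of a reading: 1 percentage point)

1. why nothing more happens at 15 h, or that something still does (it is still moving / all of the substrate has reacted / forward and back rates have come level / the partner has run out first)
2. share of the substrate used up at 15 h
3. target at 15 h, in percent of the substrate charged
4. isomer of the product at 15 h, in percent of the substrate charged
5. intermediate at 15 h, in percent of the substrate charged

- the numbers in the tables scatter by 1 percentage point (one standard deviation)
- the reaction counts as stopped when no species that holds the substrate changes by six tenths of a point or more over the second half of the time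

In Sunday's run, [target]/[isomer of the product] reads 4.64 at 0.667 h, with substrate still at 23.7%, and 4.23 at 8.00 h, a gap that a scatter of 1 percentage point on a small reading can cover. Summing each species over the samples gives 4.59, the split ratio. The readings show that it holds steady, but not whether it is a fixed branching or a balance.

Substrate reads 0% from 5.00 h, so it is the limiting reagent against 1.80 equiv of partner, and the plateau should stand at 15 h. The intermediate averages 5.87% on the plateau. Taking the three species as the whole charge, the remainder divides by the split ratio into 77.3% target and 16.8% isomer of the product.

The forecast, slightly apart from this reckoning, gives all of the substrate has reacted as the end, with 100% conversion, 77.1% target, 16.8% isomer of the product and 6.1% intermediate, holding that the “run stops simply because the substrate is consumed”.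

The flask gives all of the substrate has reacted: 100% conversion, 77.0% target, 16.7% isomer of the product and 5.50% intermediate.

    intermediate ⇌ target (K = 14.0, k = 0.0677 s⁻¹)
    intermediate ⇌ isomer of the product (K = 3.03, k = 0.0251 s⁻¹)
    substrate + intermediate → side product (k = 8.87 × 10⁻⁵ M⁻¹ s⁻¹)
    substrate + partner → intermediate + by-product (k = 8.48 × 10⁻⁴ M⁻¹ s⁻¹)

The flask's split ratio is 4.61. It is a balance, thermodynamic rather than kinetic control, because the isomer of the product returns to the intermediate: a run without that reverse step ends with 0% target instead of 77.0%. The same flask with 0.450 equiv of partner has, at 15.0 h, partner at 0% and substrate at 49.3%, and holds 6.61% isomer of the product; the split ratio of 4.59 turns that into 30.3% target, and that flask holds 30.5%.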